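The dihydropyranone ring (O1, C2, C3, C4, C4a, C8a; chromanone numbering) is read as the closed valence isomer of a 2-tigloyl β-triketone, so everything rests on the O1–C2 disconnection beside quaternary C8. In one operation a chiral phosphoric acid couples a reversible oxa-6π closure (formal 6-endo oxa-Michael addition) with an irreversible, face-selective protonation of C3. E/Z isomers and both C2 epimers funnel into the cis-(2R,3S) ring. The step exploits the enolised C8a–OH/C4=O chelate of the dearomatised carbocycle, while O5 is tied to the C6 hexanoic acid chain as a δ-lactone, leaving O8a as the only nucleophile. The precursor is an open tigloyl enol lactone that already carries the other three stereocentres.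

Key step: step 13

Assumption: in the catalyst-controlled steps 8 and 11 the named ligand antipode is the one expected from the usual quadrant models. Both antipodes are commercial, so a reversed sense of induction is corrected by exchanging the antipode. In step 13, whichever of the two commercial catalyst antipodes gives the (2R,3S) ring is meant.
Locants: coumarin numbering for 12–18, chromanone numbering of the target for 19–26. Enols are drawn as one tautomer.

Step 1
Reactants: 1 (S)-4-benzyl-1,3-oxazolidin-2-one; 2 3-methylbut-2-enoyl chloride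
Product: 3 (S)-4-benzyl-3-(3-methylbut-2-enoyl)-1,3-oxazolidin-2-one
Conditions: n-BuLi, THF, −78 °C; then 2, −78 → 0 °C
Reagents that add atoms: 3-methylbut-2-enoyl chloride (2), CC(C)=CC(=O)Cl
Why: N-acylation of the lithiated oxazolidinone with an acid chloride is the standard loading of the auxiliary for an Evans alkylation and creates no stereocentre.

Step 2
Reactants: 3 senecioyl imide; 4 prenyl bromide
Product: 5 (S)-4-benzyl-3-[(2S)-5-methyl-2-(prop-1-en-2-yl)hex-4-enoyl]-1,3-oxazolidin-2-one
Conditions: NaHMDS, THF, −78 °C; then 4, −78 → −40 °C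
Reagents that add atoms: prenyl bromide (4), CC(C)=CCBr
Why: In this deconjugative Evans asymmetric alkylation, γ-deprotonation gives the chelated (Z)-dienolate, which is alkylated at the α-carbon on the face opposite the benzyl group and so sets the future lavandulyl stereocentre (S in the imide).

Step 3
Reactants: 5 alkylated imide
Product: 6 (S)-lavandulol
Conditions: LiBH4, MeOH (1 equiv), Et2O, 0 °C
Reagents that add atoms: none
Why: Reductive cleavage of the imide with LiBH4 releases the primary alcohol without base, so the β,γ-unsaturated stereocentre should neither epimerise nor move into conjugation.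

Step 4
Reactants: 6 (S)-lavandulol
Product: 7 (S)-lavandulyl iodide
Conditions: I2, PPh3, imidazole, CH2Cl2, 0 °C
Reagents that add atoms: iodine, II
Why: The Appel iodination is an SN2 displacement at the primary carbinol carbon and leaves the neighbouring stereocentre untouched.

Step 5
Reactants: 8 prenol
Product: 9 tert-butyl 3-methylbut-2-en-1-yl carbonate
Conditions: Boc2O, DMAP (cat.), CH2Cl2, 0 °C → rt
Reagents that add atoms: di-tert-butyl dicarbonate, CC(C)(C)OC(=O)OC(=O)OC(C)(C)C
Why: DMAP-catalysed O-acylation gives a mixed carbonate that later ionises to a π-prenyl complex and releases only CO2 and non-nucleophilic tert-butoxide.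

Step 6
Reactants: 10 phloroglucinol; 11 ethyl 3-oxohexanoate
Product: 12 5,7-dihydroxy-4-propyl-2H-chromen-2-one
Conditions: conc. H2SO4, 0 °C → rt
Reagents that add atoms: ethyl 3-oxohexanoate (11), CCCC(=O)CC(=O)OCC
Why: The Pechmann condensation of the symmetric triphenol can give only one coumarin, and its lactone serves from here on as a temporary ring that masks the side-chain acid and O5.

Step 7
Reactants: 12 dihydroxypropylcoumarin; 13 propanoyl chloride
Product: 14 5,7-dihydroxy-8-propanoyl-4-propyl-2H-chromen-2-one
Conditions: AlCl3, 1,2-dichloroethane, 75 °C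
Reagents that add atoms: propanoyl chloride (13), CCC(=O)Cl
Why: Friedel–Crafts acylation of 5,7-dihydroxycoumarins goes preferentially to C8, which places the acyl carbon (future C4) next to the lactone oxygen and leaves C6 as the only free ring position.

Step 8
Reactants: 14 8-propanoylcoumarin
Product: 15 (4R)-5,7-dihydroxy-8-propanoyl-4-propyl-3,4-dihydro-2H-chromen-2-one
Conditions: Cu(OAc)2·H2O (cat.), (S)-DTBM-SEGPHOS (cat.), (EtO)2MeSiH, t-BuOH, toluene, 0 °C; aq NH4F work-up
Reagents that add atoms: none
Why: In the copper hydride-catalysed asymmetric conjugate reduction of a 4-substituted coumarin the ligand directs hydride to one face of C4 and sets the side-chain stereocentre (R), while the di-ortho-substituted, chelated aryl ketone is much less accessible.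

Step 9
Reactants: 15 (4R)-dihydrocoumarin
Product: 16 (4R)-5,7-dihydroxy-6-iodo-8-propanoyl-4-propyl-3,4-dihydro-2H-chromen-2-one
Conditions: NIS, MeCN, 0 °C
Reagents that add atoms: N-iodosuccinimide, O=C1CCC(=O)N1I
Why: Electrophilic aromatic iodination can occur only at C6, the single free position of the highly activated ring.

Step 10
Reactants: 16 aryl iodide; 7 (S)-lavandulyl iodide
Product: 18 (4R)-6-[(2R)-lavandulyl]-5,7-dihydroxy-8-propanoyl-4-propylchroman-2-one, via (S)-lavandulylzinc iodide 17 (not isolated)
Conditions: 7, Zn dust, LiCl, THF, 35 °C; then slow addition to 16, Pd(OAc)2 (cat.), SPhos (cat.), THF, rt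
Reagents that add atoms: (S)-lavandulyl iodide (7), C=C(C)[C@H](CC=C(C)C)CI
Why: The Negishi sp2–sp3 coupling forms the aryl–CH2 bond that phenolate alkylation cannot deliver with this β-branched unactivated halide, tolerates ketone, lactone and (on slow addition) phenols, and does not touch the stereocentre β to zinc (same geometry, descriptor now R).

Step 11
Reactants: 18 lavandulyl arene; 9 tert-butyl prenyl carbonate
Product: 19 (8R)-dearomatised propanoyl enol lactone
Conditions: [Pd2(dba)3]·CHCl3 (cat.), (R,R)-DACH-phenyl bisphosphine ligand (cat.), CH2Cl2, 0 °C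
Reagents that add atoms: tert-butyl 3-methylbut-2-en-1-yl carbonate (9), CC(C)=CCOC(=O)OC(C)(C)C
Why: In this Tsuji–Trost asymmetric allylic dearomatisation the acylphloroglucinol-type phenolate attacks the unsubstituted terminus of the π-prenyl complex at its lavandulyl-bearing carbon, and the chiral pocket selects one face of the planar ring, whose two flanks (chelated OH/acyl versus OH next to the lactone-bearing carbon) are very different, to set C8 (R).

Step 12
Reactants: 19 propanoyl enol lactone; 20 acetaldehyde dimethyl acetal
Product: 23 tigloyl enol lactone, via bis-TMS dienol ether 21 (not isolated), via β-methoxy ketone TMS ether 22 (not isolated)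
Conditions: TMSOTf, i-Pr2NEt, CH2Cl2, −78 °C; 20; → rt; aq citric acid work-up
Reagents that add atoms: acetaldehyde dimethyl acetal (20), CC(OC)OC
Why: One-pot enol silane formation, Mukaiyama addition to the acetal-derived oxocarbenium ion and TMSOTf/amine-induced loss of methanol give the enone without base-induced ring closure and without ever exposing a free β-hydroxyl, which could add to the acyloxy-bearing C5.

Step 13
Reactants: 23 tigloyl enol lactone
Product: 25 cis-(2R,3S)-dihydropyranone lactone, via 2H-pyran-4-ol 24 (not isolated)
Conditions: TRIP (10 mol %) as the single enantiomer required for 25, 4 Å MS, toluene, 0 °C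
Reagents that add atoms: none
Why: Proposed new method: a proton shift within the β-triketone chelate of 23 gives the exocyclic enol, a 1-oxatriene (O8a=C8a–C4a=C4(OH)–C3=C2), which closes reversibly by disrotatory oxa-6π electrocyclisation to the 2H-pyran-4-ol 24, and the phosphoric acid then acts as a bifunctional proton shuttle that converts this enol irreversibly into the C4 ketone. The closest known reaction types are the cinchona-alkaloid-catalysed intramolecular oxa-Michael addition of o-tigloylphenols to cis-2,3-dimethylchroman-4-ones, chiral phosphoric acid-catalysed intramolecular oxa-Michael additions, and Brønsted acid-catalysed electrocyclisation with enantioselective protonation of the Nazarov type, none of which has been shown on a 2-enoyl-1,3-dione enol. The single ring closes through the O1–C2 bond, formally a 6-endo-trig oxa-Michael addition of O8a to C2. C3 (S) is set by the catalyst, which delivers the proton to one face of the enol, and C2 (R) follows because protonation is fastest anti to the pseudoaxial C2 methyl group, so only the (2R)-pyranol is drained while its epimer and the E/Z isomers of 23 are fed back through ring opening (dynamic kinetic resolution) and the kinetic cis isomer results. The step needs O8a over O5 regioselectivity, secured by the δ-lactone on O5, and kinetic cis over trans selectivity, secured by the absence of base and by the fact that 25 has no acidic OH left and enolises slowly. The acid is too weak to protonate the prenyl and lavandulyl double bonds, and the stereocentres at C8, in the side chain and in the lavandulyl group are remote spectators.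

Step 14
Reactants: 25 dihydropyranone lactone
Product: 26 target acid CNP0266113.2
Conditions: LiOH, THF/H2O, 0 °C; then 1 M HCl to pH 4
Reagents that add atoms: water, O
Why: The enol lactone is a vinylogous anhydride that should be saponified far faster than C3 is deprotonated, and the resulting carboxylate/enolate dianion resists retro-oxa-Michael opening and epimerisation until the cold acidic quench frees CO2H and the chelated C5–OH.

Compound list
1 | (S)-4-benzyl-1,3-oxazolidin-2-one | O=C1N[C@@H](Cc2ccccc2)CO1 | starting material
2 | 3-methylbut-2-enoyl chloride | CC(C)=CC(=O)Cl | starting material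
3 | (S)-4-benzyl-3-(3-methylbut-2-enoyl)-1,3-oxazolidin-2-one | CC(C)=CC(=O)N1[C@@H](Cc2ccccc2)COC1=O | intermediate
4 | 1-bromo-3-methylbut-2-ene (prenyl bromide) | CC(C)=CCBr | starting material
5 | (S)-4-benzyl-3-[(2S)-5-methyl-2-(prop-1-en-2-yl)hex-4-enoyl]-1,3-oxazolidin-2-one | C=C(C)[C@H](CC=C(C)C)C(=O)N1[C@@H](Cc2ccccc2)COC1=O | intermediate
6 | (S)-lavandulol, (2S)-5-methyl-2-(prop-1-en-2-yl)hex-4-en-1-ol | C=C(C)[C@H](CC=C(C)C)CO | intermediate
7 | (S)-lavandulyl iodide, (3S)-3-(iodomethyl)-2,6-dimethylhepta-1,5-diene | C=C(C)[C@H](CC=C(C)C)CI | intermediate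
8 | 3-methylbut-2-en-1-ol (prenol) | CC(C)=CCO | starting material
9 | tert-butyl 3-methylbut-2-en-1-yl carbonate | CC(C)=CCOC(=O)OC(C)(C)C | intermediate
10 | phloroglucinol (benzene-1,3,5-triol) | Oc1cc(O)cc(O)c1 | starting material
11 | ethyl 3-oxohexanoate | CCCC(=O)CC(=O)OCC | starting material
12 | 5,7-dihydroxy-4-propyl-2H-chromen-2-one | CCCC1=CC(=O)Oc2cc(O)cc(O)c12 | intermediate
13 | propanoyl chloride | CCC(=O)Cl | starting material
14 | 5,7-dihydroxy-8-propanoyl-4-propyl-2H-chromen-2-one | CCCC1=CC(=O)Oc2c(C(=O)CC)c(O)cc(O)c12 | intermediate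
15 | (4R)-5,7-dihydroxy-8-propanoyl-4-propyl-3,4-dihydro-2H-chromen-2-one | CCC[C@@H]1CC(=O)Oc2c(C(=O)CC)c(O)cc(O)c12 | intermediate
16 | (4R)-5,7-dihydroxy-6-iodo-8-propanoyl-4-propyl-3,4-dihydro-2H-chromen-2-one | CCC[C@@H]1CC(=O)Oc2c(C(=O)CC)c(O)c(I)c(O)c12 | intermediate
17 | [(2S)-5-methyl-2-(prop-1-en-2-yl)hex-4-en-1-yl]zinc iodide | C=C(C)[C@H](CC=C(C)C)C[Zn]I | intermediate
18 | (4R)-5,7-dihydroxy-6-[(2R)-5-methyl-2-(prop-1-en-2-yl)hex-4-en-1-yl]-8-propanoyl-4-propyl-3,4-dihydro-2H-chromen-2-one | CCC[C@@H]1CC(=O)Oc2c(C(=O)CC)c(O)c(C[C@@H](CC=C(C)C)C(C)=C)c(O)c12 | intermediate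
19 | (4R,6R)-7-hydroxy-6-[(2R)-5-methyl-2-(prop-1-en-2-yl)hex-4-en-1-yl]-6-(3-methylbut-2-en-1-yl)-8-propanoyl-4-propyl-3,4-dihydro-2H-chromene-2,5(6H)-dione (C8 R in target numbering) | C=C(C)[C@H](CC=C(C)C)C[C@@]1(CC=C(C)C)C(=O)C2=C(OC(=O)C[C@H]2CCC)C(C(=O)CC)=C1O | intermediate
20 | 1,1-dimethoxyethane (acetaldehyde dimethyl acetal) | CC(OC)OC | starting material
21 | O8a-trimethylsilyl ether of 19 in which the propanoyl group is its (Z)-trimethylsilyl enol ether | C=C(C)[C@H](CC=C(C)C)C[C@@]1(CC=C(C)C)C(=O)C2=C(OC(=O)C[C@H]2CCC)C(/C(O[Si](C)(C)C)=C/C)=C1O[Si](C)(C)C | intermediate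
22 | O8a-trimethylsilyl ether of the 3-methoxy-2-methylbutanoyl analogue of 19 (mixture at the two transient side-chain centres) | C=C(C)[C@H](CC=C(C)C)C[C@@]1(CC=C(C)C)C(=O)C2=C(OC(=O)C[C@H]2CCC)C(C(=O)C(C)C(C)OC)=C1O[Si](C)(C)C | intermediate
23 | analogue of 19 with an (E)-2-methylbut-2-enoyl (tigloyl) group on C4a in place of propanoyl | C=C(C)[C@H](CC=C(C)C)C[C@@]1(CC=C(C)C)C(=O)C2=C(OC(=O)C[C@H]2CCC)C(C(=O)/C(C)=C/C)=C1O | intermediate
24 | (2R)-2,3-dimethyl-2H-pyran-4-ol fused at C4a/C8a, the C4 enol of 25 | C=C(C)[C@H](CC=C(C)C)C[C@@]1(CC=C(C)C)C(=O)C2=C(OC(=O)C[C@H]2CCC)C3=C1O[C@H](C)C(C)=C3O | intermediate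
25 | δ-lactone of the target (C5–O–C(=O) in place of C5–OH and CO2H), cis-(2R,3S), 8R, side chain R, lavandulyl R | C=C(C)[C@H](CC=C(C)C)C[C@@]1(CC=C(C)C)C(=O)C2=C(OC(=O)C[C@H]2CCC)C3=C1O[C@H](C)[C@H](C)C3=O | intermediate
26 | (3R)-3-[(2R,3S,8R)-5-hydroxy-2,3-dimethyl-8-[(2R)-5-methyl-2-(prop-1-en-2-yl)hex-4-en-1-yl]-8-(3-methylbut-2-en-1-yl)-4,7-dioxo-3,4,7,8-tetrahydro-2H-chromen-6-yl]hexanoic acid | C=C(C)[C@H](CC=C(C)C)C[C@@]1(CC=C(C)C)C(=O)C([C@H](CCC)CC(=O)O)=C(O)C2=C1O[C@H](C)[C@H](C)C2=O | target

Total step count: 14. Longest linear sequence: 9 steps (steps 6–14 from phloroglucinol; equally steps 1–4 and 10–14 from the auxiliary).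

Steps most likely to fail

Step 13 (proposed new method).
- Risks: proton transfer by the acidic enol of the substrate itself may compete with catalyst-bound protonation and erode facial control. Slow acid-catalysed enolisation of the product may let the cis isomer drift to trans. Loss of the strong enol chelate on closure may leave the open/closed equilibrium short of full conversion.
- Fallback (known chemistry): the ring closure is moved to the aromatic stage, where the alkaloid-catalysed reaction is established. It sets out from 18. The TMSOTf/i-Pr2NEt/acetal protocol of step 12 gives the o-tigloylphenol (4R)-5,7-dihydroxy-6-[(2R)-lavandulyl]-8-tigloyl-4-propylchroman-2-one F1. (−)-Quinine in chlorobenzene at rt then effects the intramolecular oxa-Michael addition through the only free ortho oxygen, to the aromatic cis-(2R,3S)-chromanone lactone F2. Tsuji–Trost dearomative prenylation of the remaining phenol of F2 with 9 under the conditions of step 11 comes back to the route at 25.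

Step 11.
- Risks: the chiral pocket may discriminate the two ring faces poorly, O-prenylation may compete, and re-ionisation of the C8–prenyl bond by Pd(0) may scramble C8.
- Fallback: classical alkylative dearomatisation without catalyst control. It sets out from 18. LiHMDS and 4 (THF, −78 → 0 °C) give 19 together with the C8 epimer of 19 F3, and the diastereomers are separated by chromatography. F3 is returned to 18 by Pd(PPh3)4/morpholine deprenylation. The sequence comes back to the route at 19.

Step 8.
- Risks: competing 1,2-reduction of the aryl ketone, over-reduction of the dihydrocoumarin to the lactol, and consumption of silane by the phenols.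
- Fallback: the order of reduction and acylation is exchanged. It sets out from 12, which carries no ketone. The same copper hydride reduction gives (4R)-5,7-dihydroxy-4-propylchroman-2-one F4. Friedel–Crafts acylation of F4 with 13 (AlCl3) comes back to the route at 15, at the price that the C8 regiochemistry must then be secured at the acylation stage.

Further compounds
F1 | step 13 | (4R)-5,7-dihydroxy-6-[(2R)-5-methyl-2-(prop-1-en-2-yl)hex-4-en-1-yl]-8-[(E)-2-methylbut-2-enoyl]-4-propyl-3,4-dihydro-2H-chromen-2-one | CCC[C@@H]1CC(=O)Oc2c(C(=O)/C(C)=C/C)c(O)c(C[C@@H](CC=C(C)C)C(C)=C)c(O)c12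
F2 | step 13 | aromatic cis-(2R,3S)-2,3-dimethylchroman-4-one fused to the (R)-4-propyl δ-lactone, free C7–OH, (2R)-lavandulyl on C8 | CCC[C@@H]1CC(=O)Oc2c3C(=O)[C@@H](C)[C@@H](C)Oc3c(C[C@@H](CC=C(C)C)C(C)=C)c(O)c12
F3 | step 11 | C8 epimer of 19 | C=C(C)[C@H](CC=C(C)C)C[C@]1(CC=C(C)C)C(=O)C2=C(OC(=O)C[C@H]2CCC)C(C(=O)CC)=C1O
F4 | step 8 | (4R)-5,7-dihydroxy-4-propyl-3,4-dihydro-2H-chromen-2-one | CCC[C@@H]1CC(=O)Oc2cc(O)cc(O)c12
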